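The readings are calculated from invented constants; noise was put on by code.

Start with an easy step: count what vanishes. Suppose each target comes from one substrate and one reagent, and each loss of target takes one further substrate. Then over any stretch, target made goes with substrate lost plus target gained, and target used goes with substrate lost minus target gained.

| flask | substrate | reagent | remark | time |
|---|---|---|---|---|
| theta | 0.53 M | 0.52 M | run made earlier |  |
| epsilon | 0.53 M | 0.82 M | run made earlier |  |
| alpha | 0.27 M | 0.371 M | run made earlier |  |
| flask | 0.53 M | 0.371 M |  | 15 min |

| run | time / min | target / % | substrate / % |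
|---|---|---|---|
| theta | 1.50 | 11.2 | 87.6 |
| theta | 3.00 | 17.2 | 76.6 |
| theta | 5.00 | 23.6 | 64.9 |
| theta | 6.00 | 26.9 | 58.8 |
| theta | 8.00 | 28.7 | 51.3 |
| theta | 10.0 | 30.6 | 43.6 |
| theta | 12.0 | 30.1 | 37.1 |
| epsilon | 1.50 | 12.7 | 84.7 |
| epsilon | 3.00 | 23.0 | 71.6 |
| epsilon | 5.00 | 29.4 | 57.7 |
| epsilon | 6.00 | 30.6 | 52.1 |
| epsilon | 8.00 | 34.4 | 43.7 |
| epsilon | 10.0 | 35.9 | 35.8 |
| epsilon | 12.0 | 37.0 | 30.5 |
| alpha | 1.00 | 5.4 | 95.2 |
| alpha | 3.00 | 13.1 | 85.1 |
| alpha | 6.00 | 21.4 | 73.3 |
| alpha | 8.00 | 25.8 | 66.0 |
| alpha | 12.0 | 30.3 | 52.6 |

(readings scatter by 0.5 percentage points)

- the state of affairs at 15 min: stopped, and by what, or still going (it is still moving / the reagent has run out first / all of the substrate has reacted)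
- how much target there is at 15 min, in percent of the substrate charged

- the reaction counts as stopped when no species that holds the substrate changes by six tenths of a point or more over the second half of the time

In the epsilon run, from 5.00 min to 12.0 min, that count gives made over used as 1.78. I assume this ratio equals κ√([substrate][reagent])/[target]. Here κ is the hand-over constant, a kind of selectivity factor, and the epsilon reading gives κ = 0.846. Target climbs while the ratio exceeds 1 and falls once it drops below, so κ√([substrate][reagent]) is the level where control changes hands.

Now compare the theta run, which has the same substrate but more reagent than the flask. At 12.0 min the theta level is 37.0%, above its target reading of 30.1%, so by this reckoning theta's target is still climbing at that reading.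

For the flask, the substrate decay of theta and epsilon, scaled to its reagent, gives 0.0720 min⁻¹. So I reckon 34.0% of the substrate in the flask at 15 min, and I assume its target has reached the crossing by then. Solving the crossing with the balance puts the flask's level at 24.5% at that time, lower than theta's at 12.0 min, with 0.131 M of reagent reckoned left. By the same decay the flask's substrate falls 24 percentage points over the second half of the time, so I commit to that target, with the flask still moving.

The forecast, higher than my level, says it is still moving and 28%, within 25% to 31%: “The substrate is still falling, so the reaction is still moving.”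

The flask gives: it is still moving, with 26.8% of target.

    substrate + reagent → target, rate k1*[substrate]^1.5*[reagent]^0.5 (k = 0.00280 M⁻¹ s⁻¹)
    substrate + target → side product (k = 0.00320 M⁻¹ s⁻¹)

In the flask at 15.0 min, with substrate at 37.2%, reagent at 36.0% of its own charge and target at 26.8%, κ gives a ratio of 0.966. The simulated ratio of making to use there is 1.00, down from 2.79 at 4.11 min. The same flask read at 60.0 min holds substrate at 6.61% and reagent at 18.4% of its own charge, so κ gives 0.374, and its target has fallen to 20.9%.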